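Everything rests on unmasking the bis-pyranone as a 3-hydroxyglutarate: ring carbons C2 of ring A (pentyl side) and C2 of ring B (ethyl side) are both at the carboxyl oxidation level, so the CH(CH3) carbons Ca and Cb beside them are ester α-carbons once the central carbon Ck is a carbinol. A single operation on the trilithio derivative of tert-butyl methyl (3S)-3-hydroxyglutarate then forges both C–CH3 bonds anti to the chelating alkoxide at Ck, which fixes the pseudo-meso Ca/Cb relationship and, because the two esters differ, its absolute sense. The methyl ester arm is later built into ring A, the tert-butyl arm into ring B, and Ck is oxidised last.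

Key step: step 3

Assumption: 4-methylheptane-3,5-dione (20) is taken as purchasable, and the CH(CH3) and carbinol centres created in steps 5, 7 and 12 are left as mixtures because oxidation and ring closure erase every one of them.

Step 1
Reactants: 1 (3R)-3-[(tert-butyldimethylsilyl)oxy]-5-methoxy-5-oxopentanoic acid
Product: 2 1-tert-butyl 5-methyl (3S)-3-[(tert-butyldimethylsilyl)oxy]pentanedioate
Conditions: t-BuOC(=NH)CCl3 (2 equiv), cyclohexane/CH2Cl2, rt
Reagents that add atoms: tert-butyl 2,2,2-trichloroacetimidate, CC(C)(C)OC(=N)C(Cl)(Cl)Cl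
Why: Imidate esterification, in which the acid protonates the trichloroacetimidate and is O-alkylated by the tert-butyl cation it releases, is mild enough to keep the silyl ether and methyl ester; the carbinol carbon is untouched and its descriptor changes from R to S only because the ranking of the two arms changes.

Step 2
Reactants: 2 1-tert-butyl 5-methyl (3S)-3-[(tert-butyldimethylsilyl)oxy]pentanedioate
Product: 3 1-tert-butyl 5-methyl (3S)-3-hydroxypentanedioate
Conditions: HF·pyridine, THF, 0 °C to rt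
Reagents that add atoms: none
Why: Fluoride desilylation under weakly acidic, non-basic conditions should free the carbinol without β-elimination, retro-aldol cleavage or ester exchange, and both esters are inert to HF·pyridine.

Step 3
Reactants: 3 1-tert-butyl 5-methyl (3S)-3-hydroxypentanedioate; 4 iodomethane
Product: 6 1-tert-butyl 5-methyl (2S,3S,4R)-3-hydroxy-2,4-dimethylpentanedioate, via trilithium alkoxide bis(enolate) 5 (not isolated)
Conditions: LiN(iPr)2 (3.4 equiv), THF, −78 to −20 °C; then CH3I (6 equiv), DMPU, −78 to −10 °C; aq. NH4Cl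
Reagents that add atoms: iodomethane, CI
Why: LiN(iPr)2 removes the O–H proton and then both ester α-protons, giving a trilithium species in which each enolate is held with the central alkoxide in a six-membered O–Li–O chelate. CH3I should attack each enolate carbon on the face turned away from the remainder of the carbinol chain, so each new C–CH3 bond forms anti to the C3 oxygen; the closest known reaction type is the Fráter–Seebach alkylation of β-hydroxy ester dianions, here run at both α-carbons of one molecule. No ring is closed; Ca and Cb are each set by 1,2-induction from the C3 alkoxide through the chelate, and the second methylation sees the same control element because the alkoxide stays in place. The step needs C- over O-methylation, single over geminal methylation and anti over syn delivery at both ends, which lithium chelation, the soft electrophile and the absence of free base after alkylation should secure. Because the methyl and tert-butyl esters make C3 a true stereocentre, the anti,anti product is one enantiomer, with the methyl ester on the arm destined for ring A.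

Step 4
Reactants: 6 1-tert-butyl 5-methyl (2S,3S,4R)-3-hydroxy-2,4-dimethylpentanedioate
Product: 7 1-tert-butyl 5-methyl (2S,3S,4R)-3-[(tert-butyldimethylsilyl)oxy]-2,4-dimethylpentanedioate
Conditions: TBSOTf (1.2 equiv), 2,6-lutidine, CH2Cl2, −78 to 0 °C
Reagents that add atoms: tert-butyldimethylsilyl trifluoromethanesulfonate, CC(C)(C)[Si](C)(C)OS(=O)(=O)C(F)(F)F
Why: Silyl triflate silylation of the hindered secondary alcohol in slight excess at low temperature leaves the tert-butyl ester alone, and the ether keeps Ck from being oxidised or forming hemiketals until both rings exist.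

Step 5
Reactants: 8 pentan-3-one; 9 hexanal
Product: 11 5-hydroxy-4-methyldecan-3-one, via lithium pent-2-en-3-olate 10 (not isolated)
Conditions: LiN(iPr)2, THF, −78 °C; then 9, −78 °C; aq. NH4Cl
Reagents that add atoms: none
Why: Directed aldol addition of the kinetic lithium enolate of the symmetrical ketone to the aldehyde gives the two new stereocentres as a mixture, which does not matter because both carbons become sp2 in ring A.

Step 6
Reactants: 7 1-tert-butyl 5-methyl (2S,3S,4R)-3-[(tert-butyldimethylsilyl)oxy]-2,4-dimethylpentanedioate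
Product: 12 tert-butyl (2S,3S,4R)-3-[(tert-butyldimethylsilyl)oxy]-2,4-dimethyl-5-oxopentanoate
Conditions: iBu2AlH (1.1 equiv), CH2Cl2, −78 °C; MeOH, then aq. KNaC4H4O6
Reagents that add atoms: none
Why: Partial ester reduction, in which iBu2AlH adds once to the methyl ester and the aluminium hemiacetal holds at −78 °C until quench while the bulkier tert-butyl ester reacts far more slowly; no base is present, so Ca keeps its configuration.

Step 7
Reactants: 11 5-hydroxy-4-methyldecan-3-one; 12 tert-butyl (2S,3S,4R)-3-[(tert-butyldimethylsilyl)oxy]-2,4-dimethyl-5-oxopentanoate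
Product: 14 tert-butyl (2S,3S,4S)-3-[(tert-butyldimethylsilyl)oxy]-5,9-dihydroxy-2,4,6,8-tetramethyl-7-oxotetradecanoate, via dilithium aldolate dianion 13 (not isolated)
Conditions: 11 (1.5 equiv), LiN(iPr)2 (2.0 equiv per 11), THF, −78 °C; then 12, −78 °C; aq. NH4Cl at −78 °C
Reagents that add atoms: none
Why: Aldolate dianion aldol reaction, in which after O–H removal the second equivalent of amide should deprotonate only the ethyl CH2 (the alkoxide shields the CH between C=O and C–O) and the enolate adds to the aldehyde faster than it can enolise it; the new carbinol and CH(CH3) centres are mixtures erased in steps 8 and 9.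

Step 8
Reactants: 14 tert-butyl (2S,3S,4S)-3-[(tert-butyldimethylsilyl)oxy]-5,9-dihydroxy-2,4,6,8-tetramethyl-7-oxotetradecanoate
Product: 15 tert-butyl (2S,3S,4R)-3-[(tert-butyldimethylsilyl)oxy]-2,4,6,8-tetramethyl-5,7,9-trioxotetradecanoate
Conditions: Dess–Martin periodinane (3 equiv), NaHCO3, CH2Cl2, 0 °C to rt
Reagents that add atoms: none
Why: Dess–Martin oxidation converts both secondary carbinols to ketones under buffered, non-basic conditions, so Ca, which is α to only one carbonyl, should not epimerise and the silyl ether and ester survive.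

Step 9
Reactants: 15 tert-butyl (2S,3S,4R)-3-[(tert-butyldimethylsilyl)oxy]-2,4,6,8-tetramethyl-5,7,9-trioxotetradecanoate
Product: 16 tert-butyl (2S,3S,4R)-3-[(tert-butyldimethylsilyl)oxy]-4-(3,5-dimethyl-4-oxo-6-pentyl-4H-pyran-2-yl)-2-methylpentanoate
Conditions: PPh3, CCl4, THF, rt
Reagents that add atoms: none
Why: Cyclodehydration of the 1,3,5-triketone under neutral Appel-type conditions, in which one terminal enol oxygen is activated as an oxyphosphonium and the enol oxygen of the other terminal carbonyl displaces Ph3PO by addition–elimination to close ring A; with the Ck oxygen silylated only this 4-pyranone can form, and Ca is not touched.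

Step 10
Reactants: 16 tert-butyl (2S,3S,4R)-3-[(tert-butyldimethylsilyl)oxy]-4-(3,5-dimethyl-4-oxo-6-pentyl-4H-pyran-2-yl)-2-methylpentanoate
Product: 18 (2S,3S,4R)-3-[(tert-butyldimethylsilyl)oxy]-4-(3,5-dimethyl-4-oxo-6-pentyl-4H-pyran-2-yl)-2-methylpentanoic acid, via trimethylsilyl ester 17 (not isolated)
Conditions: Me3SiOTf, 2,6-lutidine, CH2Cl2, 0 °C to rt; aq. citric acid work-up
Reagents that add atoms: none
Why: Silyl triflate cleavage of the tert-butyl ester (carbonyl O-silylation, loss of isobutene) gives the trimethylsilyl ester, hydrolysed on work-up; the secondary tert-butyldimethylsilyl ether is stable to these conditions and reversible O-silylation of ring A does no harm.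

Step 11
Reactants: 18 (2S,3S,4R)-3-[(tert-butyldimethylsilyl)oxy]-4-(3,5-dimethyl-4-oxo-6-pentyl-4H-pyran-2-yl)-2-methylpentanoic acid
Product: 19 (2S,3S,4R)-3-[(tert-butyldimethylsilyl)oxy]-4-(3,5-dimethyl-4-oxo-6-pentyl-4H-pyran-2-yl)-N-methoxy-N,2-dimethylpentanamide
Conditions: MeNH(OMe)·HCl, EDC·HCl, HOBt, N-methylmorpholine, CH2Cl2, 0 °C to rt
Reagents that add atoms: N,O-dimethylhydroxylamine hydrochloride, CNOC.Cl
Why: Carbodiimide/HOBt amide coupling through the benzotriazolyl active ester, which avoids ketene formation and so should keep Cb intact.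

Step 12
Reactants: 19 (2S,3S,4R)-3-[(tert-butyldimethylsilyl)oxy]-4-(3,5-dimethyl-4-oxo-6-pentyl-4H-pyran-2-yl)-N-methoxy-N,2-dimethylpentanamide; 20 4-methylheptane-3,5-dione
Product: 22 2-[(2R,3S,4S)-3-[(tert-butyldimethylsilyl)oxy]-4,6,8-trimethyl-5,7,9-trioxoundecan-2-yl]-3,5-dimethyl-6-pentyl-4H-pyran-4-one, via dilithium diketone dianion 21 (not isolated)
Conditions: 20 (2.5 equiv), LiN(iPr)2 (2.0 equiv per 20), THF, −78 to 0 °C; then 19, −78 to −30 °C; aq. NH4Cl
Reagents that add atoms: none
Why: γ-Acylation of a 1,3-diketone dianion by a Weinreb amide, in which the terminal carbanion of the symmetrical dianion (one regioisomer only) adds to the amide and the ketone is released only on quench, so a single acyl transfer occurs; the amide α-carbon Cb should not be deprotonated at low temperature.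

Step 13
Reactants: 22 2-[(2R,3S,4S)-3-[(tert-butyldimethylsilyl)oxy]-4,6,8-trimethyl-5,7,9-trioxoundecan-2-yl]-3,5-dimethyl-6-pentyl-4H-pyran-4-one
Product: 23 2-[(2R,3R,4S)-3-[(tert-butyldimethylsilyl)oxy]-4-(6-ethyl-3,5-dimethyl-4-oxo-4H-pyran-2-yl)pentan-2-yl]-3,5-dimethyl-6-pentyl-4H-pyran-4-one
Conditions: PPh3, CCl4, THF, rt
Reagents that add atoms: none
Why: The same neutral Appel-type cyclodehydration of a 1,3,5-triketone closes ring B by enol-oxygen attack on the oxyphosphonium-activated terminal carbonyl carbon, with Cb untouched and ring A inert.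

Step 14
Reactants: 23 2-[(2R,3R,4S)-3-[(tert-butyldimethylsilyl)oxy]-4-(6-ethyl-3,5-dimethyl-4-oxo-4H-pyran-2-yl)pentan-2-yl]-3,5-dimethyl-6-pentyl-4H-pyran-4-one
Product: 24 2-[(2R,3R,4S)-4-(6-ethyl-3,5-dimethyl-4-oxo-4H-pyran-2-yl)-3-hydroxypentan-2-yl]-3,5-dimethyl-6-pentyl-4H-pyran-4-one
Conditions: HF·pyridine, THF, rt
Reagents that add atoms: none
Why: Fluoride desilylation under acidic rather than basic conditions avoids dehydration or retro-aldol cleavage of the β-hydroxy pyranone.

Step 15
Reactants: 24 2-[(2R,3R,4S)-4-(6-ethyl-3,5-dimethyl-4-oxo-4H-pyran-2-yl)-3-hydroxypentan-2-yl]-3,5-dimethyl-6-pentyl-4H-pyran-4-one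
Product: 25 2-[(2S,4R)-4-(6-ethyl-3,5-dimethyl-4-oxo-4H-pyran-2-yl)-3-oxopentan-2-yl]-3,5-dimethyl-6-pentyl-4H-pyran-4-one
Conditions: Dess–Martin periodinane, NaHCO3, CH2Cl2, 0 °C to rt
Reagents that add atoms: none
Why: Dess–Martin oxidation of the secondary carbinol to the ketone under buffered neutral conditions is placed last because Ca and Cb become doubly activated (ketone and pyranone) only now, so they never meet base.

Compound list

1 | (3R)-3-[(tert-butyldimethylsilyl)oxy]-5-methoxy-5-oxopentanoic acid | COC(=O)C[C@H](O[Si](C)(C)C(C)(C)C)CC(=O)O | starting material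
2 | 1-tert-butyl 5-methyl (3S)-3-[(tert-butyldimethylsilyl)oxy]pentanedioate | COC(=O)C[C@H](O[Si](C)(C)C(C)(C)C)CC(=O)OC(C)(C)C | intermediate
3 | 1-tert-butyl 5-methyl (3S)-3-hydroxypentanedioate | COC(=O)C[C@H](O)CC(=O)OC(C)(C)C | intermediate
4 | iodomethane | CI | starting material
5 | trilithium (3S)-1-tert-butoxy-5-methoxypenta-1,4-diene-1,3,5-tris(olate) | COC([O-])=C[C@H]([O-])C=C([O-])OC(C)(C)C.[Li+].[Li+].[Li+] | intermediate
6 | 1-tert-butyl 5-methyl (2S,3S,4R)-3-hydroxy-2,4-dimethylpentanedioate | COC(=O)[C@H](C)[C@H](O)[C@H](C)C(=O)OC(C)(C)C | intermediate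
7 | 1-tert-butyl 5-methyl (2S,3S,4R)-3-[(tert-butyldimethylsilyl)oxy]-2,4-dimethylpentanedioate | COC(=O)[C@H](C)[C@H](O[Si](C)(C)C(C)(C)C)[C@H](C)C(=O)OC(C)(C)C | intermediate
8 | pentan-3-one | CCC(=O)CC | starting material
9 | hexanal | CCCCCC=O | starting material
10 | lithium pent-2-en-3-olate | CC=C([O-])CC.[Li+] | intermediate
11 | 5-hydroxy-4-methyldecan-3-one (diastereomer mixture) | CCCCCC(O)C(C)C(=O)CC | intermediate
12 | tert-butyl (2S,3S,4R)-3-[(tert-butyldimethylsilyl)oxy]-2,4-dimethyl-5-oxopentanoate | O=C[C@H](C)[C@H](O[Si](C)(C)C(C)(C)C)[C@H](C)C(=O)OC(C)(C)C | intermediate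
13 | dilithium 4-methyldec-2-ene-3,5-bis(olate) | CCCCCC([O-])C(C)C([O-])=CC.[Li+].[Li+] | intermediate
14 | tert-butyl (2S,3S,4S)-3-[(tert-butyldimethylsilyl)oxy]-5,9-dihydroxy-2,4,6,8-tetramethyl-7-oxotetradecanoate (mixture at C5, C6, C8, C9) | CCCCCC(O)C(C)C(=O)C(C)C(O)[C@H](C)[C@H](O[Si](C)(C)C(C)(C)C)[C@H](C)C(=O)OC(C)(C)C | intermediate
15 | tert-butyl (2S,3S,4R)-3-[(tert-butyldimethylsilyl)oxy]-2,4,6,8-tetramethyl-5,7,9-trioxotetradecanoate (C6, C8 enolisable) | CCCCCC(=O)C(C)C(=O)C(C)C(=O)[C@H](C)[C@H](O[Si](C)(C)C(C)(C)C)[C@H](C)C(=O)OC(C)(C)C | intermediate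
16 | tert-butyl (2S,3S,4R)-3-[(tert-butyldimethylsilyl)oxy]-4-(3,5-dimethyl-4-oxo-6-pentyl-4H-pyran-2-yl)-2-methylpentanoate | CCCCCc1oc([C@H](C)[C@H](O[Si](C)(C)C(C)(C)C)[C@H](C)C(=O)OC(C)(C)C)c(C)c(=O)c1C | intermediate
17 | trimethylsilyl (2S,3S,4R)-3-[(tert-butyldimethylsilyl)oxy]-4-(3,5-dimethyl-4-oxo-6-pentyl-4H-pyran-2-yl)-2-methylpentanoate | CCCCCc1oc([C@H](C)[C@H](O[Si](C)(C)C(C)(C)C)[C@H](C)C(=O)O[Si](C)(C)C)c(C)c(=O)c1C | intermediate
18 | (2S,3S,4R)-3-[(tert-butyldimethylsilyl)oxy]-4-(3,5-dimethyl-4-oxo-6-pentyl-4H-pyran-2-yl)-2-methylpentanoic acid | CCCCCc1oc([C@H](C)[C@H](O[Si](C)(C)C(C)(C)C)[C@H](C)C(=O)O)c(C)c(=O)c1C | intermediate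
19 | (2S,3S,4R)-3-[(tert-butyldimethylsilyl)oxy]-4-(3,5-dimethyl-4-oxo-6-pentyl-4H-pyran-2-yl)-N-methoxy-N,2-dimethylpentanamide | CCCCCc1oc([C@H](C)[C@H](O[Si](C)(C)C(C)(C)C)[C@H](C)C(=O)N(C)OC)c(C)c(=O)c1C | intermediate
20 | 4-methylheptane-3,5-dione | CCC(=O)C(C)C(=O)CC | starting material
21 | dilithium 4-methylhepta-2,4-diene-3,5-bis(olate) | CC=C([O-])C(C)=C([O-])CC.[Li+].[Li+] | intermediate
22 | 2-[(2R,3S,4S)-3-[(tert-butyldimethylsilyl)oxy]-4,6,8-trimethyl-5,7,9-trioxoundecan-2-yl]-3,5-dimethyl-6-pentyl-4H-pyran-4-one (C6, C8 enolisable) | CCCCCc1oc([C@H](C)[C@H](O[Si](C)(C)C(C)(C)C)[C@H](C)C(=O)C(C)C(=O)C(C)C(=O)CC)c(C)c(=O)c1C | intermediate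
23 | 2-[(2R,3R,4S)-3-[(tert-butyldimethylsilyl)oxy]-4-(6-ethyl-3,5-dimethyl-4-oxo-4H-pyran-2-yl)pentan-2-yl]-3,5-dimethyl-6-pentyl-4H-pyran-4-one | CCCCCc1oc([C@H](C)[C@H](O[Si](C)(C)C(C)(C)C)[C@H](C)c2oc(CC)c(C)c(=O)c2C)c(C)c(=O)c1C | intermediate
24 | 2-[(2R,3R,4S)-4-(6-ethyl-3,5-dimethyl-4-oxo-4H-pyran-2-yl)-3-hydroxypentan-2-yl]-3,5-dimethyl-6-pentyl-4H-pyran-4-one | CCCCCc1oc([C@H](C)[C@H](O)[C@H](C)c2oc(CC)c(C)c(=O)c2C)c(C)c(=O)c1C | intermediate
25 | 2-[(2S,4R)-4-(6-ethyl-3,5-dimethyl-4-oxo-4H-pyran-2-yl)-3-oxopentan-2-yl]-3,5-dimethyl-6-pentyl-4H-pyran-4-one | CCCCCc1oc([C@H](C)C(=O)[C@H](C)c2oc(CC)c(C)c(=O)c2C)c(C)c(=O)c1C | target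

Total step count: 15. Longest linear sequence: 14 (steps 1–4 and 6–15; step 5 is a one-step side branch).

Steps most likely to fail

Step 3. The third deprotonation may stall in an aggregated dilithio species so that only one arm is methylated, enolate–ester proton transfer may erode the anti selectivity, and β-elimination of the alkoxide may compete on warming. The fallback sets out from 3 and makes the two C–CH3 bonds in two separate dianion methylations (LiN(iPr)2 2.2 equiv, CH3I, THF/DMPU each time). The first operation should give the anti mono-methyl alcohols 1-tert-butyl 5-methyl (2S,3S)-3-hydroxy-2-methylpentanedioate F1 and 5-tert-butyl 1-methyl (2R,3R)-3-hydroxy-2-methylpentanedioate F2, which differ only in the arm that reacted. Both are carried through a second identical operation and converge on 6, where the route is rejoined.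

Step 12. Proton transfer from the lateral C–H bonds of ring A (pentyl CH2 and Ca–H) to the strongly basic dianion may outrun its slow addition to the hindered amide, and a Ca anion could then expel silanolate. The fallback sets out from acid 18 and swaps the acyl transfer for an aldehyde addition followed by oxidation. Carbodiimide thioesterification (EtSH, EDC·HCl, cat. DMAP) gives S-ethyl (2S,3S,4R)-3-[(tert-butyldimethylsilyl)oxy]-4-(3,5-dimethyl-4-oxo-6-pentyl-4H-pyran-2-yl)-2-methylpentanethioate F3. Fukuyama reduction (Et3SiH, Pd/C, acetone) gives (2S,3S,4R)-3-[(tert-butyldimethylsilyl)oxy]-4-(3,5-dimethyl-4-oxo-6-pentyl-4H-pyran-2-yl)-2-methylpentanal F4. Dianion 21 adds to this aldehyde at −78 °C, faster than any proton transfer, to give 2-[(2R,3R,4R)-3-[(tert-butyldimethylsilyl)oxy]-5-hydroxy-4,6,8-trimethyl-7,9-dioxoundecan-2-yl]-3,5-dimethyl-6-pentyl-4H-pyran-4-one F5. Dess–Martin oxidation then comes back to the route at triketone 22.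

Step 7. The second deprotonation of the lithium aldolate may be slow or not fully regioselective, the dianion or the bis-aldolate may fragment by retro-aldol reaction on warming, and unreacted amide base may enolise aldehyde 12. The fallback sets out from 11 and uses a protected mono-enolate. Silylation (Et3SiCl, imidazole) gives 4-methyl-5-[(triethylsilyl)oxy]decan-3-one F6, whose simple lithium enolate (LiN(iPr)2, 1 equiv) adds to 12 to give tert-butyl (2S,3S,4S)-3-[(tert-butyldimethylsilyl)oxy]-5-hydroxy-2,4,6,8-tetramethyl-7-oxo-9-[(triethylsilyl)oxy]tetradecanoate F7. Selective removal of the triethylsilyl ether (PPTS, MeOH) comes back to the route at diol 14.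

Further compounds

F1 | step 3 | 1-tert-butyl 5-methyl (2S,3S)-3-hydroxy-2-methylpentanedioate | COC(=O)C[C@H](O)[C@H](C)C(=O)OC(C)(C)C
F2 | step 3 | 5-tert-butyl 1-methyl (2R,3R)-3-hydroxy-2-methylpentanedioate | COC(=O)[C@H](C)[C@H](O)CC(=O)OC(C)(C)C
F3 | step 12 | S-ethyl (2S,3S,4R)-3-[(tert-butyldimethylsilyl)oxy]-4-(3,5-dimethyl-4-oxo-6-pentyl-4H-pyran-2-yl)-2-methylpentanethioate | CCCCCc1oc([C@H](C)[C@H](O[Si](C)(C)C(C)(C)C)[C@H](C)C(=O)SCC)c(C)c(=O)c1C
F4 | step 12 | (2S,3S,4R)-3-[(tert-butyldimethylsilyl)oxy]-4-(3,5-dimethyl-4-oxo-6-pentyl-4H-pyran-2-yl)-2-methylpentanal | CCCCCc1oc([C@H](C)[C@H](O[Si](C)(C)C(C)(C)C)[C@H](C)C=O)c(C)c(=O)c1C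
F5 | step 12 | 2-[(2R,3R,4R)-3-[(tert-butyldimethylsilyl)oxy]-5-hydroxy-4,6,8-trimethyl-7,9-dioxoundecan-2-yl]-3,5-dimethyl-6-pentyl-4H-pyran-4-one | CCCCCc1oc([C@H](C)[C@H](O[Si](C)(C)C(C)(C)C)[C@H](C)C(O)C(C)C(=O)C(C)C(=O)CC)c(C)c(=O)c1C
F6 | step 7 | 4-methyl-5-[(triethylsilyl)oxy]decan-3-one | CCCCCC(O[Si](CC)(CC)CC)C(C)C(=O)CC
F7 | step 7 | tert-butyl (2S,3S,4S)-3-[(tert-butyldimethylsilyl)oxy]-5-hydroxy-2,4,6,8-tetramethyl-7-oxo-9-[(triethylsilyl)oxy]tetradecanoate | CCCCCC(O[Si](CC)(CC)CC)C(C)C(=O)C(C)C(O)[C@H](C)[C@H](O[Si](C)(C)C(C)(C)C)[C@H](C)C(=O)OC(C)(C)C
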